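**Retrosynthetic overview**

- Mulberrofuran X is reached by deprotection of a fully protected 2-arylbenzofuran. Its furan ring (O1–C2=C3) is closed last, by an intramolecular Wittig reaction between a ring B carboxylic acid and a geranylated ring A (2-hydroxybenzyl)phosphonium salt.
- The ring B acid comes from an aryl bromide (bromine–lithium exchange, CO2). The bromide comes from a dihydrobenzofuran-3-carboxylate by saponification and reductive decarboxylation of the temporary C3' carboxyl group.
- The strategy rests on the O1'–C2'H(CMe2OH)–C3'H2 segment of the dihydrofuran ring: C2' is an ether carbon bonded to O1' and to the carbinol carbon, and C3' is benzylic. The C3'–C2' bond is therefore made by insertion of a benzylic rhodium carbenoid into the O–CH2 group of an aryl 2-silyloxy-2-methylpropyl ether, which closes the ring and sets C2'.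
- The diazo ester comes from 5-bromoresorcinol by formylation, hydrogen-bond-controlled differentiation of the two phenols, opening of 2,2-dimethyloxirane, one-carbon homologation and diazo transfer. The phosphonium salt comes from resorcinol and geranyl bromide by two directed ortho-metalations.
- Order of ring formation: dihydrofuran ring first (step 10), furan ring of the benzofuran second (step 21); both benzene rings are bought.

Key step: step 10

Assumption: Rh2(S-PTTL)4 is taken to select the hydrogen that leads to the (2R) ether carbon; should the tert-alkyl-substituted ether turn the usual sense round, the mirror-image catalyst Rh2(R-PTTL)4 would be used with nothing else changed.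

**Ring B: steps 1–13**

Step 1
Reactants: 1 5-bromoresorcinol
Product: 3 2-bromo-4,6-dihydroxybenzaldehyde, via aryl iminium chloride 2 (not isolated)
Conditions: POCl3, DMF, MeCN, −15 °C → rt; then H2O, 50 °C
Reagents that add atoms: N,N-dimethylformamide CN(C)C=O; water O
Why: Vilsmeier–Haack formylation: the chloroiminium ion attacks the resorcinol ring para to one hydroxyl group and ortho to the other (the position next to bromine, as in the formylation of orcinol), and hydrolysis of iminium salt 2 frees the aldehyde.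

Step 2
Reactants: 3 2-bromo-4,6-dihydroxybenzaldehyde
Product: 4 2-bromo-6-hydroxy-4-(methoxymethoxy)benzaldehyde
Conditions: MOMCl (1.05 equiv), i-Pr2NEt, CH2Cl2, 0 °C
Reagents that add atoms: chloromethyl methyl ether COCCl
Why: O-alkylation with an α-chloro ether (Williamson type): the 6-OH is tied up in a hydrogen bond to the formyl oxygen, so one equivalent of MOMCl should go to the free 4-OH.

Step 3
Reactants: 4 2-bromo-6-hydroxy-4-(methoxymethoxy)benzaldehyde; 5 2,2-dimethyloxirane
Product: 6 2-bromo-6-(2-hydroxy-2-methylpropoxy)-4-(methoxymethoxy)benzaldehyde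
Conditions: 5 (4 equiv), K2CO3 (0.3 equiv), DMF, 90 °C, sealed tube
Reagents that add atoms: none
Why: Base-catalysed SN2 ring opening of the epoxide: the phenoxide attacks the unsubstituted CH2 carbon of 5 and leaves the tertiary alcohol, while the MOM ether, the aldehyde and the aryl bromide are inert to K2CO3.

Step 4
Reactants: 6 2-bromo-6-(2-hydroxy-2-methylpropoxy)-4-(methoxymethoxy)benzaldehyde
Product: 7 2-bromo-6-[2-(tert-butyldimethylsilyloxy)-2-methylpropoxy]-4-(methoxymethoxy)benzaldehyde
Conditions: TBSOTf, 2,6-lutidine, CH2Cl2, −78 → 0 °C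
Reagents that add atoms: tert-butyldimethylsilyl triflate CC(C)(C)[Si](C)(C)OS(=O)(=O)C(F)(F)F
Why: Silylation of a hindered tertiary alcohol with a silyl triflate: 2,6-lutidine takes up the triflic acid so that the MOM acetal and the non-enolisable aldehyde are not touched.

Step 5
Reactants: 7 2-bromo-6-[2-(tert-butyldimethylsilyloxy)-2-methylpropoxy]-4-(methoxymethoxy)benzaldehyde
Product: 8 1-bromo-3-[2-(tert-butyldimethylsilyloxy)-2-methylpropoxy]-2-(2-methoxyethenyl)-5-(methoxymethoxy)benzene (E/Z mixture)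
Conditions: MeOCH2PPh3Cl, KN(SiMe3)2, THF, 0 °C → rt
Reagents that add atoms: (methoxymethyl)triphenylphosphonium chloride COC[P+](c1ccccc1)(c1ccccc1)c1ccccc1.[Cl-]
Why: Wittig olefination with methoxymethylenetriphenylphosphorane: the non-enolisable, electron-rich aldehyde should add the reactive ylide cleanly, and the E/Z mixture of enol ethers is of no consequence.

Step 6
Reactants: 8 1-bromo-3-[2-(tert-butyldimethylsilyloxy)-2-methylpropoxy]-2-(2-methoxyethenyl)-5-(methoxymethoxy)benzene
Product: 10 2-{2-bromo-6-[2-(tert-butyldimethylsilyloxy)-2-methylpropoxy]-4-(methoxymethoxy)phenyl}acetaldehyde, via α-mercurio aldehyde 9 (not isolated)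
Conditions: Hg(OAc)2, THF/H2O, 0 °C; then aq. KI, rt
Reagents that add atoms: water O
Why: Oxymercuration–demercuration of an enol ether: mercury adds at the benzylic carbon and water at the acetal carbon with loss of methanol to give 9, and iodide then removes mercury, so the aldehyde is set free at neutral pH with the MOM ether and the silyl ether intact.

Step 7
Reactants: 10 2-{2-bromo-6-[2-(tert-butyldimethylsilyloxy)-2-methylpropoxy]-4-(methoxymethoxy)phenyl}acetaldehyde
Product: 11 2-{2-bromo-6-[2-(tert-butyldimethylsilyloxy)-2-methylpropoxy]-4-(methoxymethoxy)phenyl}acetic acid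
Conditions: NaClO2, NaH2PO4, 2-methyl-2-butene, t-BuOH/H2O, 0 °C → rt
Reagents that add atoms: sodium chlorite [Na+].[O-]Cl=O
Why: Pinnick oxidation: chlorous acid oxidises only the aldehyde, and 2-methyl-2-butene traps the hypochlorous acid before it can chlorinate the electron-rich ring.

Step 8
Reactants: 11 2-{2-bromo-6-[2-(tert-butyldimethylsilyloxy)-2-methylpropoxy]-4-(methoxymethoxy)phenyl}acetic acid
Product: 12 methyl 2-{2-bromo-6-[2-(tert-butyldimethylsilyloxy)-2-methylpropoxy]-4-(methoxymethoxy)phenyl}acetate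
Conditions: MeI, K2CO3, DMF, rt
Reagents that add atoms: iodomethane CI
Why: SN2 O-methylation of the carboxylate, which is mild enough for the acetal and the silyl ether.

Step 9
Reactants: 12 methyl 2-{2-bromo-6-[2-(tert-butyldimethylsilyloxy)-2-methylpropoxy]-4-(methoxymethoxy)phenyl}acetate
Product: 13 methyl 2-{2-bromo-6-[2-(tert-butyldimethylsilyloxy)-2-methylpropoxy]-4-(methoxymethoxy)phenyl}-2-diazoacetate
Conditions: 4-acetamidobenzenesulfonyl azide, DBU, MeCN, 0 °C → rt
Reagents that add atoms: 4-acetamidobenzenesulfonyl azide CC(=O)Nc1ccc(cc1)S(=O)(=O)N=[N+]=[N-]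
Why: Regitz diazo transfer: DBU forms the benzylic ester enolate, which attacks the terminal nitrogen of the sulfonyl azide and loses the sulfonamide to give the aryldiazoacetate.

Step 10
Reactants: 13 methyl 2-{2-bromo-6-[2-(tert-butyldimethylsilyloxy)-2-methylpropoxy]-4-(methoxymethoxy)phenyl}-2-diazoacetate
Product: 14 methyl (2R,3S)-4-bromo-2-[2-(tert-butyldimethylsilyloxy)propan-2-yl]-6-(methoxymethoxy)-2,3-dihydrobenzofuran-3-carboxylate (cis)
Conditions: dirhodium tetrakis[N-phthaloyl-(S)-tert-leucinate], Rh2(S-PTTL)4 (1 mol %), toluene, −40 °C → rt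
Reagents that add atoms: none
Why: Rh2(S-PTTL)4 expels N2 from 13 to give a rhodium-bound aryl(methoxycarbonyl)carbenoid, which inserts into one C–H bond of the ArO–CH2 group through a three-centre, hydride-transfer-like transition state in which the ether oxygen stabilises the developing positive charge. The closest known reaction type is the dirhodium carboxylate-catalysed enantioselective intramolecular C–H insertion of ortho-alkoxyaryl diazoacetates into ether α-C–H bonds, which gives cis-2,3-dihydrobenzofuran-3-carboxylates. The dihydrofuran ring is closed by 1,5-C–H insertion, that is by forming the C3–C2 bond between the carbenoid carbon and the ether carbon five atoms away. C2 is set by the catalyst, whose four phthalimido-tert-leucinate ligands select one of the two enantiotopic hydrogens, while C3 is set relative to C2 by the insertion geometry (cis, kinetic) and does not matter because it is removed in steps 11 and 12. The step needs site selectivity for the O–CH2 hydrogens over the C-methyl, Si-methyl and OCH2O hydrogens and over the arene; this is secured because the O–CH2 group is the only oxygen-activated C–H site within reach of a five-membered closure (the neighbouring carbinol carbon is quaternary), the MOM group sits para and the bromine is inert.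

Step 11
Reactants: 14 methyl (2R,3S)-4-bromo-2-[2-(tert-butyldimethylsilyloxy)propan-2-yl]-6-(methoxymethoxy)-2,3-dihydrobenzofuran-3-carboxylate
Product: 15 (2R,3R)-4-bromo-2-[2-(tert-butyldimethylsilyloxy)propan-2-yl]-6-(methoxymethoxy)-2,3-dihydrobenzofuran-3-carboxylic acid (trans expected; a cis share is carried along)
Conditions: LiOH, THF/MeOH/H2O, 50 °C; then dilute HCl to pH 4, 0 °C
Reagents that add atoms: lithium hydroxide [Li+].[OH-]
Why: Ester saponification: hydroxide cleaves the methyl ester after base-mediated epimerisation at C3 to the less hindered trans isomer, while C2 is untouched because ring opening of the C3 enolate would be a disfavoured retro-5-endo-trig oxa-Michael process.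

Step 12
Reactants: 15 (2R,3R)-4-bromo-2-[2-(tert-butyldimethylsilyloxy)propan-2-yl]-6-(methoxymethoxy)-2,3-dihydrobenzofuran-3-carboxylic acid
Product: 17 (2R)-4-bromo-2-[2-(tert-butyldimethylsilyloxy)propan-2-yl]-6-(methoxymethoxy)-2,3-dihydrobenzofuran, via thiohydroxamate ester 16 (not isolated)
Conditions: N-hydroxypyridine-2-thione, DCC, DMAP (cat.), CH2Cl2, rt, dark; then t-BuSH (large excess), hv (tungsten lamp), rt
Reagents that add atoms: none
Why: Barton reductive decarboxylation: thiohydroxamate ester 16 fragments in a radical chain to CO2 and the benzylic C3 radical, which takes a hydrogen atom from the thiol, and neither the C2 stereocentre nor the aryl bromide takes part because no tin hydride is used.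

Step 13
Reactants: 17 (2R)-4-bromo-2-[2-(tert-butyldimethylsilyloxy)propan-2-yl]-6-(methoxymethoxy)-2,3-dihydrobenzofuran
Product: 19 (2R)-2-[2-(tert-butyldimethylsilyloxy)propan-2-yl]-6-(methoxymethoxy)-2,3-dihydrobenzofuran-4-carboxylic acid, via aryllithium 18 (not isolated)
Conditions: t-BuLi (2.1 equiv), THF, −78 °C; CO2; then dilute HCl to pH 4, 0 °C
Reagents that add atoms: carbon dioxide O=C=O
Why: Bromine–lithium exchange followed by carboxylation: exchange with t-BuLi at −78 °C is faster than any ortho-lithiation next to the MOM ether, and aryllithium 18 adds to CO2.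

**Ring A: steps 14–20**

Step 14
Reactants: 20 resorcinol
Product: 21 1,3-bis(methoxymethoxy)benzene
Conditions: MOMCl, i-Pr2NEt, CH2Cl2, 0 °C → rt
Reagents that add atoms: chloromethyl methyl ether COCCl
Why: O-alkylation of both phenols with the α-chloro ether (MOM protection), which installs the two directing groups for the metalations that follow.

Step 15
Reactants: 21 1,3-bis(methoxymethoxy)benzene; 22 geranyl bromide
Product: 24 2-[(2E)-3,7-dimethylocta-2,6-dienyl]-1,3-bis(methoxymethoxy)benzene, via 2-lithio-1,3-bis(methoxymethoxy)benzene 23 (not isolated)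
Conditions: n-BuLi, THF, 0 °C → rt; CuBr·SMe2 (10 mol %), 22, −78 °C → rt
Reagents that add atoms: none
Why: Directed ortho-metalation followed by copper-catalysed allylic substitution: the position between the two MOM ethers is lithiated selectively, and the aryl copper species displaces the primary allylic bromide at its CH2 carbon with the E double bond unchanged.

Step 16
Reactants: 24 2-[(2E)-3,7-dimethylocta-2,6-dienyl]-1,3-bis(methoxymethoxy)benzene
Product: 26 3-[(2E)-3,7-dimethylocta-2,6-dienyl]-2,4-bis(methoxymethoxy)benzaldehyde, via aryllithium 25 (not isolated)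
Conditions: n-BuLi, TMEDA, THF, 0 °C; DMF; then H2O
Reagents that add atoms: N,N-dimethylformamide CN(C)C=O
Why: Directed ortho-metalation and formylation: a MOM ether directs lithiation to the adjacent ring position (both such positions are equivalent), and aryllithium 25 adds to DMF.

Step 17
Reactants: 26 3-[(2E)-3,7-dimethylocta-2,6-dienyl]-2,4-bis(methoxymethoxy)benzaldehyde
Product: 27 3-[(2E)-3,7-dimethylocta-2,6-dienyl]-2,4-dihydroxybenzaldehyde
Conditions: HCl (3 M) in MeOH, rt
Reagents that add atoms: none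
Why: Acid-catalysed acetal cleavage (transacetalisation to dimethoxymethane): both MOM ethers fall at room temperature, where the geranyl chain, flanked by phenols that the formyl group deactivates, should not yet cyclise to a chroman.

Step 18
Reactants: 27 3-[(2E)-3,7-dimethylocta-2,6-dienyl]-2,4-dihydroxybenzaldehyde
Product: 28 3-[(2E)-3,7-dimethylocta-2,6-dienyl]-2-hydroxy-4-(triisopropylsilyloxy)benzaldehyde
Conditions: TIPSCl, imidazole, DMF, 0 °C → rt
Reagents that add atoms: chlorotriisopropylsilane CC(C)[Si](Cl)(C(C)C)C(C)C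
Why: Selective silylation of a phenol: the 2-OH is hydrogen-bonded to the aldehyde and crowded, so the bulky silyl chloride should react at the 4-OH only.

Step 19
Reactants: 28 3-[(2E)-3,7-dimethylocta-2,6-dienyl]-2-hydroxy-4-(triisopropylsilyloxy)benzaldehyde
Product: 29 2-[(2E)-3,7-dimethylocta-2,6-dienyl]-6-(hydroxymethyl)-3-(triisopropylsilyloxy)phenol
Conditions: NaBH4, THF/MeOH, 0 °C
Reagents that add atoms: none
Why: Hydride reduction of the aldehyde with NaBH4, which leaves the aryl silyl ether and the alkenes alone.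

Step 20
Reactants: 29 2-[(2E)-3,7-dimethylocta-2,6-dienyl]-6-(hydroxymethyl)-3-(triisopropylsilyloxy)phenol
Product: 30 {3-[(2E)-3,7-dimethylocta-2,6-dienyl]-2-hydroxy-4-(triisopropylsilyloxy)benzyl}triphenylphosphonium bromide
Conditions: PPh3·HBr, MeCN, rt
Reagents that add atoms: triphenylphosphine hydrobromide [Br-].c1ccc(cc1)[PH+](c1ccccc1)c1ccccc1
Why: Phosphonium salt formation from an ortho-hydroxybenzyl alcohol: mild acid ionises the benzylic alcohol, activated by the ortho and para oxygen atoms, to an ortho-quinone methide that PPh3 traps, at a temperature at which the aryl silyl ether and the geranyl chain should survive.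

**Union and end game: steps 21–23**

Step 21
Reactants: 19 (2R)-2-[2-(tert-butyldimethylsilyloxy)propan-2-yl]-6-(methoxymethoxy)-2,3-dihydrobenzofuran-4-carboxylic acid; 30 {3-[(2E)-3,7-dimethylocta-2,6-dienyl]-2-hydroxy-4-(triisopropylsilyloxy)benzyl}triphenylphosphonium bromide
Product: 33 2-{(2R)-2-[2-(tert-butyldimethylsilyloxy)propan-2-yl]-6-(methoxymethoxy)-2,3-dihydrobenzofuran-4-yl}-7-[(2E)-3,7-dimethylocta-2,6-dienyl]-6-(triisopropylsilyloxy)benzofuran, via acid chloride 31 (not isolated), via ester phosphonium bromide 32 (not isolated)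
Conditions: 19, 1-chloro-N,N,2-trimethylprop-1-en-1-amine, CH2Cl2, 0 °C → rt; then 30, Et3N, DMAP (cat.), toluene, rt → 110 °C
Reagents that add atoms: none
Why: Phenol acylation followed by intramolecular Wittig olefination of the ester carbonyl: acid chloride 31, made under neutral conditions, acylates the phenol of 30, and the ylide formed from 32 with Et3N closes the furan ring (C2=C3) with loss of Ph3PO.

Step 22
Reactants: 33 2-{(2R)-2-[2-(tert-butyldimethylsilyloxy)propan-2-yl]-6-(methoxymethoxy)-2,3-dihydrobenzofuran-4-yl}-7-[(2E)-3,7-dimethylocta-2,6-dienyl]-6-(triisopropylsilyloxy)benzofuran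
Product: 35 (2R)-2-[2-(tert-butyldimethylsilyloxy)propan-2-yl]-4-{7-[(2E)-3,7-dimethylocta-2,6-dienyl]-6-(triisopropylsilyloxy)benzofuran-2-yl}-2,3-dihydrobenzofuran-6-ol, via aryl trimethylsilyl ether 34 (not isolated)
Conditions: TMSOTf, 2,2′-bipyridyl, MeCN, 0 °C → rt; then H2O
Reagents that add atoms: none
Why: Acetal cleavage by silyl triflate and 2,2′-bipyridyl: the silylated bipyridinium activates the MOM ether and carries off the methoxymethyl group to give silyl ether 34, which water hydrolyses, so no protic acid meets the geranyl chain or the two bulky silyl ethers.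

Step 23
Reactants: 35 (2R)-2-[2-(tert-butyldimethylsilyloxy)propan-2-yl]-4-{7-[(2E)-3,7-dimethylocta-2,6-dienyl]-6-(triisopropylsilyloxy)benzofuran-2-yl}-2,3-dihydrobenzofuran-6-ol
Product: 36 mulberrofuran X, (2R)-4-{7-[(2E)-3,7-dimethylocta-2,6-dienyl]-6-hydroxybenzofuran-2-yl}-2-(2-hydroxypropan-2-yl)-2,3-dihydrobenzofuran-6-ol
Conditions: Bu4NF, THF, rt → 50 °C
Reagents that add atoms: none
Why: Fluoride-mediated desilylation: fluoride cleaves the aryl triisopropylsilyl ether at once and, on warming, the tertiary silyl ether, under basic conditions that cannot cyclise the geranyl chain or ionise the tertiary alcohol.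

**Compound list**

1 | 5-bromoresorcinol | Oc1cc(O)cc(Br)c1 | starting material
2 | [(2-bromo-4,6-dihydroxyphenyl)methylidene]dimethylammonium chloride | C[N+](C)=Cc1c(Br)cc(O)cc1O.[Cl-] | intermediate
3 | 2-bromo-4,6-dihydroxybenzaldehyde | O=Cc1c(Br)cc(O)cc1O | intermediate
4 | 2-bromo-6-hydroxy-4-(methoxymethoxy)benzaldehyde | O=Cc1c(Br)cc(OCOC)cc1O | intermediate
5 | 2,2-dimethyloxirane | CC1(C)CO1 | starting material
6 | 2-bromo-6-(2-hydroxy-2-methylpropoxy)-4-(methoxymethoxy)benzaldehyde | O=Cc1c(Br)cc(OCOC)cc1OCC(C)(C)O | intermediate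
7 | 2-bromo-6-[2-(tert-butyldimethylsilyloxy)-2-methylpropoxy]-4-(methoxymethoxy)benzaldehyde | O=Cc1c(Br)cc(OCOC)cc1OCC(C)(C)O[Si](C)(C)C(C)(C)C | intermediate
8 | 1-bromo-3-[2-(tert-butyldimethylsilyloxy)-2-methylpropoxy]-2-(2-methoxyethenyl)-5-(methoxymethoxy)benzene (E/Z mixture) | COC=Cc1c(Br)cc(OCOC)cc1OCC(C)(C)O[Si](C)(C)C(C)(C)C | intermediate
9 | 2-(acetoxymercurio)-2-{2-bromo-6-[2-(tert-butyldimethylsilyloxy)-2-methylpropoxy]-4-(methoxymethoxy)phenyl}acetaldehyde | CC(=O)O[Hg]C(C=O)c1c(Br)cc(OCOC)cc1OCC(C)(C)O[Si](C)(C)C(C)(C)C | intermediate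
10 | 2-{2-bromo-6-[2-(tert-butyldimethylsilyloxy)-2-methylpropoxy]-4-(methoxymethoxy)phenyl}acetaldehyde | O=CCc1c(Br)cc(OCOC)cc1OCC(C)(C)O[Si](C)(C)C(C)(C)C | intermediate
11 | 2-{2-bromo-6-[2-(tert-butyldimethylsilyloxy)-2-methylpropoxy]-4-(methoxymethoxy)phenyl}acetic acid | OC(=O)Cc1c(Br)cc(OCOC)cc1OCC(C)(C)O[Si](C)(C)C(C)(C)C | intermediate
12 | methyl 2-{2-bromo-6-[2-(tert-butyldimethylsilyloxy)-2-methylpropoxy]-4-(methoxymethoxy)phenyl}acetate | COC(=O)Cc1c(Br)cc(OCOC)cc1OCC(C)(C)O[Si](C)(C)C(C)(C)C | intermediate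
13 | methyl 2-{2-bromo-6-[2-(tert-butyldimethylsilyloxy)-2-methylpropoxy]-4-(methoxymethoxy)phenyl}-2-diazoacetate | COC(=O)C(=[N+]=[N-])c1c(Br)cc(OCOC)cc1OCC(C)(C)O[Si](C)(C)C(C)(C)C | intermediate
14 | methyl (2R,3S)-4-bromo-2-[2-(tert-butyldimethylsilyloxy)propan-2-yl]-6-(methoxymethoxy)-2,3-dihydrobenzofuran-3-carboxylate (cis) | Brc1cc(OCOC)cc2c1[C@H](C(=O)OC)[C@H](C(C)(C)O[Si](C)(C)C(C)(C)C)O2 | intermediate
15 | (2R,3R)-4-bromo-2-[2-(tert-butyldimethylsilyloxy)propan-2-yl]-6-(methoxymethoxy)-2,3-dihydrobenzofuran-3-carboxylic acid (trans) | Brc1cc(OCOC)cc2c1[C@@H](C(=O)O)[C@H](C(C)(C)O[Si](C)(C)C(C)(C)C)O2 | intermediate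
16 | 2-thioxopyridin-1(2H)-yl (2R,3R)-4-bromo-2-[2-(tert-butyldimethylsilyloxy)propan-2-yl]-6-(methoxymethoxy)-2,3-dihydrobenzofuran-3-carboxylate | Brc1cc(OCOC)cc2c1[C@@H](C(=O)On3ccccc3=S)[C@H](C(C)(C)O[Si](C)(C)C(C)(C)C)O2 | intermediate
17 | (2R)-4-bromo-2-[2-(tert-butyldimethylsilyloxy)propan-2-yl]-6-(methoxymethoxy)-2,3-dihydrobenzofuran | Brc1cc(OCOC)cc2c1C[C@H](C(C)(C)O[Si](C)(C)C(C)(C)C)O2 | intermediate
18 | (2R)-2-[2-(tert-butyldimethylsilyloxy)propan-2-yl]-4-lithio-6-(methoxymethoxy)-2,3-dihydrobenzofuran | [Li]c1cc(OCOC)cc2c1C[C@H](C(C)(C)O[Si](C)(C)C(C)(C)C)O2 | intermediate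
19 | (2R)-2-[2-(tert-butyldimethylsilyloxy)propan-2-yl]-6-(methoxymethoxy)-2,3-dihydrobenzofuran-4-carboxylic acid | OC(=O)c1cc(OCOC)cc2c1C[C@H](C(C)(C)O[Si](C)(C)C(C)(C)C)O2 | intermediate
20 | resorcinol | Oc1cccc(O)c1 | starting material
21 | 1,3-bis(methoxymethoxy)benzene | COCOc1cccc(OCOC)c1 | intermediate
22 | geranyl bromide | CC(C)=CCC/C(C)=C/CBr | starting material
23 | 2-lithio-1,3-bis(methoxymethoxy)benzene | [Li]c1c(OCOC)cccc1OCOC | intermediate
24 | 2-[(2E)-3,7-dimethylocta-2,6-dienyl]-1,3-bis(methoxymethoxy)benzene | COCOc1cccc(OCOC)c1C/C=C(C)/CCC=C(C)C | intermediate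
25 | 3-[(2E)-3,7-dimethylocta-2,6-dienyl]-2,4-bis(methoxymethoxy)phenyllithium | [Li]c1ccc(OCOC)c(C/C=C(C)/CCC=C(C)C)c1OCOC | intermediate
26 | 3-[(2E)-3,7-dimethylocta-2,6-dienyl]-2,4-bis(methoxymethoxy)benzaldehyde | O=Cc1ccc(OCOC)c(C/C=C(C)/CCC=C(C)C)c1OCOC | intermediate
27 | 3-[(2E)-3,7-dimethylocta-2,6-dienyl]-2,4-dihydroxybenzaldehyde | O=Cc1ccc(O)c(C/C=C(C)/CCC=C(C)C)c1O | intermediate
28 | 3-[(2E)-3,7-dimethylocta-2,6-dienyl]-2-hydroxy-4-(triisopropylsilyloxy)benzaldehyde | O=Cc1ccc(O[Si](C(C)C)(C(C)C)C(C)C)c(C/C=C(C)/CCC=C(C)C)c1O | intermediate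
29 | 2-[(2E)-3,7-dimethylocta-2,6-dienyl]-6-(hydroxymethyl)-3-(triisopropylsilyloxy)phenol | OCc1ccc(O[Si](C(C)C)(C(C)C)C(C)C)c(C/C=C(C)/CCC=C(C)C)c1O | intermediate
30 | {3-[(2E)-3,7-dimethylocta-2,6-dienyl]-2-hydroxy-4-(triisopropylsilyloxy)benzyl}triphenylphosphonium bromide | [Br-].Oc1c(C[P+](c2ccccc2)(c2ccccc2)c2ccccc2)ccc(O[Si](C(C)C)(C(C)C)C(C)C)c1C/C=C(C)/CCC=C(C)C | intermediate
31 | (2R)-2-[2-(tert-butyldimethylsilyloxy)propan-2-yl]-6-(methoxymethoxy)-2,3-dihydrobenzofuran-4-carbonyl chloride | ClC(=O)c1cc(OCOC)cc2c1C[C@H](C(C)(C)O[Si](C)(C)C(C)(C)C)O2 | intermediate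
32 | aryl ester of acid 19 with the phenol of 30, as the triphenylphosphonium bromide | [Br-].O=C(Oc1c(C[P+](c2ccccc2)(c2ccccc2)c2ccccc2)ccc(O[Si](C(C)C)(C(C)C)C(C)C)c1C/C=C(C)/CCC=C(C)C)c1cc(OCOC)cc2c1C[C@H](C(C)(C)O[Si](C)(C)C(C)(C)C)O2 | intermediate
33 | 2-{(2R)-2-[2-(tert-butyldimethylsilyloxy)propan-2-yl]-6-(methoxymethoxy)-2,3-dihydrobenzofuran-4-yl}-7-[(2E)-3,7-dimethylocta-2,6-dienyl]-6-(triisopropylsilyloxy)benzofuran | CC(C)=CCC/C(C)=C/Cc1c(O[Si](C(C)C)(C(C)C)C(C)C)ccc2cc(-c3cc(OCOC)cc4c3C[C@H](C(C)(C)O[Si](C)(C)C(C)(C)C)O4)oc12 | intermediate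
34 | trimethylsilyl ether of phenol 35 | CC(C)=CCC/C(C)=C/Cc1c(O[Si](C(C)C)(C(C)C)C(C)C)ccc2cc(-c3cc(O[Si](C)(C)C)cc4c3C[C@H](C(C)(C)O[Si](C)(C)C(C)(C)C)O4)oc12 | intermediate
35 | (2R)-2-[2-(tert-butyldimethylsilyloxy)propan-2-yl]-4-{7-[(2E)-3,7-dimethylocta-2,6-dienyl]-6-(triisopropylsilyloxy)benzofuran-2-yl}-2,3-dihydrobenzofuran-6-ol | CC(C)=CCC/C(C)=C/Cc1c(O[Si](C(C)C)(C(C)C)C(C)C)ccc2cc(-c3cc(O)cc4c3C[C@H](C(C)(C)O[Si](C)(C)C(C)(C)C)O4)oc12 | intermediate
36 | mulberrofuran X | CC(C)=CCC/C(C)=C/Cc1c(O)ccc2cc(-c3cc(O)cc4c3C[C@H](C(C)(C)O)O4)oc12 | target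

**Step count**

Total step count: 23. Longest linear sequence: 16 (steps 1–13, then 21–23).

**Steps most likely to fail**

1. Step 10. Insertion into the crowded, neopentyl-type O–CH2 group may be slow enough for carbene dimerisation to compete, and the catalyst may discriminate poorly between the two enantiotopic hydrogens. The fallback sets out from 4 and comes back at 17; it builds the same ring by epoxide opening instead.
 - Phenol 4 would be acylated with Boc2O (i-Pr2NEt, DMAP cat.) to 3-bromo-2-formyl-5-(methoxymethoxy)phenyl tert-butyl carbonate F1 and reduced with NaBH4 to 3-bromo-2-(hydroxymethyl)-5-(methoxymethoxy)phenyl tert-butyl carbonate F2.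
 - Excess 2-methylprop-1-enylmagnesium bromide (THF, −78 → 0 °C) would trigger Boc migration and loss of tert-butyl carbonate to an ortho-quinone methide, which takes up the alkenyl Grignard reagent by 1,4-addition to give 3-bromo-5-(methoxymethoxy)-2-(3-methylbut-2-enyl)phenol F3.
 - Silylation (TBSCl, imidazole) would give tert-butyl[3-bromo-5-(methoxymethoxy)-2-(3-methylbut-2-enyl)phenoxy]dimethylsilane F4.
 - Shi epoxidation with the enantiomer of the fructose-derived ketone (KHSO5, K2CO3 buffer, MeCN/dimethoxymethane/H2O, 0 °C) should give (3S)-3-{[2-bromo-6-(tert-butyldimethylsilyloxy)-4-(methoxymethoxy)phenyl]methyl}-2,2-dimethyloxirane F5.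
 - Bu4NF would free the phenoxide, which opens the epoxide at its CH carbon with inversion (5-exo-tet) to (R)-2-[4-bromo-6-(methoxymethoxy)-2,3-dihydrobenzofuran-2-yl]propan-2-ol F6; TBSOTf/2,6-lutidine then gives 17.

2. Step 21. The ylide may be C-acylated by acid chloride that has not yet reacted, and its attack on the electron-rich, ortho-substituted aryl ester may be sluggish, so that ring closure is outrun. The fallback sets out from 17 and 24 and comes back at 36; it makes the furan ring by alkyne cycloisomerisation.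
 - Bromide 17 would undergo Sonogashira coupling with trimethylsilylacetylene (PdCl2(MeCN)2, XPhos, Cs2CO3, MeCN, 80 °C) to (2R)-2-[2-(tert-butyldimethylsilyloxy)propan-2-yl]-6-(methoxymethoxy)-4-[(trimethylsilyl)ethynyl]-2,3-dihydrobenzofuran F7.
 - K2CO3/MeOH would give (2R)-2-[2-(tert-butyldimethylsilyloxy)propan-2-yl]-4-ethynyl-6-(methoxymethoxy)-2,3-dihydrobenzofuran F8.
 - Arene 24 would be lithiated as in step 16 and quenched with 1,2-diiodoethane to 1-[(2E)-3,7-dimethylocta-2,6-dienyl]-3-iodo-2,6-bis(methoxymethoxy)benzene F9.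
 - Sonogashira coupling of F8 with F9 (Pd(PPh3)2Cl2, CuI, Et3N, THF, 50 °C) would give the diarylalkyne (2R)-2-[2-(tert-butyldimethylsilyloxy)propan-2-yl]-4-({3-[(2E)-3,7-dimethylocta-2,6-dienyl]-2,4-bis(methoxymethoxy)phenyl}ethynyl)-6-(methoxymethoxy)-2,3-dihydrobenzofuran F10.
 - Removal of the three MOM groups under the conditions of step 22 would give the triol 2-[(2E)-3,7-dimethylocta-2,6-dienyl]-4-({(2R)-2-[2-(tert-butyldimethylsilyloxy)propan-2-yl]-6-hydroxy-2,3-dihydrobenzofuran-4-yl}ethynyl)benzene-1,3-diol F11.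
 - Bu4NF in THF at 60 °C would then add the phenoxide next to the alkyne in a 5-endo-dig closure of the furan ring and remove the tertiary silyl group, which gives 36.

3. Step 12. Hydrogen transfer from the alkanethiol to the stabilised benzylic C3 radical is slow, so recombination of that radical with the pyridylthio group may take over. The fallback sets out from 15 and comes back at 17 and makes no new compound; it drops the thiohydroxamate chain.
 - The free acid 15 would be decarboxylated by single-electron oxidation of its carboxylate with photoexcited 9-mesityl-10-methylacridinium tetrafluoroborate (5 mol %, blue LEDs, CF3CH2OH, i-Pr2NEt 20 mol %).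
 - The benzylic radical would be quenched by thiophenol formed in the flask from PhSSPh (10 mol %), a faster hydrogen donor with no thiocarbonyl group to trap the radical.

**Further compounds**

F1 | step 10 | 3-bromo-2-formyl-5-(methoxymethoxy)phenyl tert-butyl carbonate | O=Cc1c(Br)cc(OCOC)cc1OC(=O)OC(C)(C)C
F2 | step 10 | 3-bromo-2-(hydroxymethyl)-5-(methoxymethoxy)phenyl tert-butyl carbonate | OCc1c(Br)cc(OCOC)cc1OC(=O)OC(C)(C)C
F3 | step 10 | 3-bromo-5-(methoxymethoxy)-2-(3-methylbut-2-enyl)phenol | CC(C)=CCc1c(Br)cc(OCOC)cc1O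
F4 | step 10 | tert-butyl[3-bromo-5-(methoxymethoxy)-2-(3-methylbut-2-enyl)phenoxy]dimethylsilane | CC(C)=CCc1c(Br)cc(OCOC)cc1O[Si](C)(C)C(C)(C)C
F5 | step 10 | (3S)-3-{[2-bromo-6-(tert-butyldimethylsilyloxy)-4-(methoxymethoxy)phenyl]methyl}-2,2-dimethyloxirane | CC1(C)O[C@H]1Cc1c(Br)cc(OCOC)cc1O[Si](C)(C)C(C)(C)C
F6 | step 10 | (R)-2-[4-bromo-6-(methoxymethoxy)-2,3-dihydrobenzofuran-2-yl]propan-2-ol | Brc1cc(OCOC)cc2c1C[C@H](C(C)(C)O)O2
F7 | step 21 | (2R)-2-[2-(tert-butyldimethylsilyloxy)propan-2-yl]-6-(methoxymethoxy)-4-[(trimethylsilyl)ethynyl]-2,3-dihydrobenzofuran | C[Si](C)(C)C#Cc1cc(OCOC)cc2c1C[C@H](C(C)(C)O[Si](C)(C)C(C)(C)C)O2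
F8 | step 21 | (2R)-2-[2-(tert-butyldimethylsilyloxy)propan-2-yl]-4-ethynyl-6-(methoxymethoxy)-2,3-dihydrobenzofuran | C#Cc1cc(OCOC)cc2c1C[C@H](C(C)(C)O[Si](C)(C)C(C)(C)C)O2
F9 | step 21 | 1-[(2E)-3,7-dimethylocta-2,6-dienyl]-3-iodo-2,6-bis(methoxymethoxy)benzene | Ic1ccc(OCOC)c(C/C=C(C)/CCC=C(C)C)c1OCOC
F10 | step 21 | (2R)-2-[2-(tert-butyldimethylsilyloxy)propan-2-yl]-4-({3-[(2E)-3,7-dimethylocta-2,6-dienyl]-2,4-bis(methoxymethoxy)phenyl}ethynyl)-6-(methoxymethoxy)-2,3-dihydrobenzofuran | CC(C)=CCC/C(C)=C/Cc1c(OCOC)ccc(C#Cc2cc(OCOC)cc3c2C[C@H](C(C)(C)O[Si](C)(C)C(C)(C)C)O3)c1OCOC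
F11 | step 21 | 2-[(2E)-3,7-dimethylocta-2,6-dienyl]-4-({(2R)-2-[2-(tert-butyldimethylsilyloxy)propan-2-yl]-6-hydroxy-2,3-dihydrobenzofuran-4-yl}ethynyl)benzene-1,3-diol | CC(C)=CCC/C(C)=C/Cc1c(O)ccc(C#Cc2cc(O)cc3c2C[C@H](C(C)(C)O[Si](C)(C)C(C)(C)C)O3)c1O
F0 | step 12 | none | none
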